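**Retrosynthetic overview**

1. The cyclohexenedione (syncarpic acid) ring is made last, in one operation. It is cut at the bond between C4 (the ring carbon that carries the benzylic CH) and C5 (the enol carbon, C–OH), and at the bond between C3 (ketone) and C2 (CMe2).
2. This leads back to a C9 keto ester (from dimethylketene dimer) and an (S)-4-isopropyl-3,4-dihydrocoumarin. In the latter an ortho oxygen of the phloroglucinol ring holds the future C3 as an aryl ester, a temporary lactone ring that the key step opens again.
3. Enabling feature: C4 is the only carbon of that ring able to bear hydrogen (C2 and C6 are quaternary CMe2 carbons). The open-chain 3,5-dioxo ester therefore has one enolisable CH2 and one ester, and the enolised 1,3,5-trione is a thermodynamic sink. The closure copies the Claisen cyclisation of a polyketide chain.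
4. The benzylic stereocentre is set earlier by an amine-catalysed conjugate addition of the acylphloroglucinol to (E)-4-methylpent-2-enal.
5. Ring order: aromatic ring (present from the start), lactol then lactone ring (steps 2 and 3, temporary), cyclohexenedione ring (step 5).

Key step: step 5

Remark: the lactol and lactone of steps 2 and 3 are drawn closed onto the hydroxyl para to the ketone (the most acidic one); closure onto the other ortho hydroxyl would give a ring isomer that loses the same C–O bond in step 5 and leads to the same product.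

**Route**

Step 1
Reactants: 1 2-methylbenzene-1,3,5-triol; 2 2-methylpropanoyl chloride
Product: 3 1-(2,4,6-trihydroxy-3-methylphenyl)-2-methylpropan-1-one
Conditions: AlCl3 (3.5 equiv), PhNO2/CH2Cl2, 0 to 40 °C; ice, aq. HCl
Reagents that add atoms: none
Why: Friedel–Crafts acylation of a phloroglucinol, in which the two free ring positions of 1 are equivalent and the first acyl group deactivates the ring against a second acylation.

Step 2
Reactants: 3 1-(2,4,6-trihydroxy-3-methylphenyl)-2-methylpropan-1-one; 4 (E)-4-methylpent-2-enal
Product: 6 1-[(4S)-2,5,7-trihydroxy-8-methyl-4-(propan-2-yl)-3,4-dihydro-2H-chromen-6-yl]-2-methylpropan-1-one (both anomers at C2), via open-chain aldehyde 5 (not isolated)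
Conditions: (S)-2-[diphenyl(trimethylsilyloxy)methyl]pyrrolidine (20 mol %), PhCO2H (20 mol %), 4 (1.2 equiv), toluene, 0 °C
Reagents that add atoms: none
Why: Amine-catalysed Friedel–Crafts-type conjugate addition of a hydroxyarene to an enal (iminium activation) followed by hemiacetal formation, in which the only free ring carbon of 3 should add to C3 of the (E)-iminium ion on the face away from the diphenyl(trimethylsilyloxy)methyl group of the S catalyst (the Re face at C3), setting the S configuration, before the liberated aldehyde closes onto an ortho hydroxyl.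

Step 3
Reactants: 6 1-[(4S)-2,5,7-trihydroxy-8-methyl-4-(propan-2-yl)-3,4-dihydro-2H-chromen-6-yl]-2-methylpropan-1-one
Product: 7 (4S)-5,7-dihydroxy-8-methyl-6-(2-methylpropanoyl)-4-(propan-2-yl)-3,4-dihydro-2H-chromen-2-one
Conditions: (n-Pr4N)RuO4 (5 mol %), N-methylmorpholine N-oxide (1.5 equiv), 4 Å molecular sieves, CH2Cl2, 0 °C to rt
Reagents that add atoms: none
Why: Ley–Griffith oxidation of a lactol to the lactone, expected to be much faster than attack on the hydrogen-bonded, acyl-deactivated phenols, and the stereocentre is β to the new carbonyl and cannot epimerise.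

Step 4
Reactants: 8 2,2,4,4-tetramethylcyclobutane-1,3-dione
Product: 9 methyl 2,2,4-trimethyl-3-oxopentanoate
Conditions: NaOMe (5 mol %), MeOH, rt to 40 °C
Reagents that add atoms: methanol, CO
Why: Base-catalysed retro-Claisen ring opening of a strained, non-enolisable cyclobutane-1,3-dione by methanol, where the catalytic base and mild temperature should stop the reaction after the first cleavage.

Step 5
Reactants: 7 (4S)-5,7-dihydroxy-8-methyl-6-(2-methylpropanoyl)-4-(propan-2-yl)-3,4-dihydro-2H-chromen-2-one; 9 methyl 2,2,4-trimethyl-3-oxopentanoate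
Product: 12 5-hydroxy-2,2,6,6-tetramethyl-4-{(1S)-2-methyl-1-[2,4,6-trihydroxy-3-methyl-5-(2-methylpropanoyl)phenyl]propyl}cyclohex-4-ene-1,3-dione (the target), via lithium enolate 10 (not isolated), via open-chain dioxo ester 11 (not isolated)
Conditions: 9 (5 equiv), LiN(i-Pr)2 (4.8 equiv), THF, −78 to 0 °C; then 7 in THF/DMPU, −78 °C to rt; 1 M HCl, 0 °C
Reagents that add atoms: none
Why: Proposed new method: a one-pot crossed Claisen/Dieckmann [4+2] annulation, in which the fully substituted lithium enolate 10 is C-acylated by the aryl-ester carbonyl of lactone 7 (phenoxide as leaving group) to give dioxo ester 11, whose only enolisable position, the CH2 next to the benzylic carbon, is deprotonated by excess 10 and attacks the methyl ester to close the six-membered ring in a 6-(enolendo)-exo-trig Dieckmann closure. The closest known reaction types are the acylation of ketone enolates by lactones and aryl esters, the Dieckmann cyclisation of 5-oxo esters to cyclohexane-1,3-diones and the base-induced rearrangement of enol lactones to cyclic 1,3-diones; new is their merger on a fully substituted enolate to give a 4-substituted syncarpic acid directly. O-Acylation of 10 and O-closure of the second enolate would give enol esters that the tethered phenoxide or the liberated methoxide can reopen, so both bond formations should funnel to the C-acylated product, which leaves the equilibria as the enolate of the β-triketone. Regioselectivity is secured by the two quaternary CMe2 carbons, which leave one CH2 and one methoxycarbonyl group as the only possible partners, and chemoselectivity over the aryl ketone by its two ortho phenoxides and its hindrance. No stereocentre is formed: the benzylic centre set in step 2 is not enolisable and cannot undergo retro-Michael cleavage while the triketone is held as its enolate. Cold, dilute acid then releases 12 without cyclodehydration.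

**Compound list**

1 | 2-methylbenzene-1,3,5-triol (2-methylphloroglucinol) | Cc1c(O)cc(O)cc1O | starting material
2 | 2-methylpropanoyl chloride | CC(C)C(Cl)=O | starting material
3 | 1-(2,4,6-trihydroxy-3-methylphenyl)-2-methylpropan-1-one | CC(C)C(=O)c1c(O)cc(O)c(C)c1O | intermediate
4 | (E)-4-methylpent-2-enal | CC(C)/C=C/C=O | starting material
5 | (3S)-4-methyl-3-[2,4,6-trihydroxy-3-methyl-5-(2-methylpropanoyl)phenyl]pentanal (open-chain aldehyde, not isolated) | CC(C)C(=O)c1c(O)c(C)c(O)c([C@@H](CC=O)C(C)C)c1O | intermediate
6 | 1-[(4S)-2,5,7-trihydroxy-8-methyl-4-(propan-2-yl)-3,4-dihydro-2H-chromen-6-yl]-2-methylpropan-1-one (lactol, both anomers at C2) | CC(C)C(=O)c1c(O)c(C)c2OC(O)C[C@@H](C(C)C)c2c1O | intermediate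
7 | (4S)-5,7-dihydroxy-8-methyl-6-(2-methylpropanoyl)-4-(propan-2-yl)-3,4-dihydro-2H-chromen-2-one (lactone) | CC(C)C(=O)c1c(O)c(C)c2OC(=O)C[C@@H](C(C)C)c2c1O | intermediate
8 | 2,2,4,4-tetramethylcyclobutane-1,3-dione | CC1(C)C(=O)C(C)(C)C1=O | starting material
9 | methyl 2,2,4-trimethyl-3-oxopentanoate | COC(=O)C(C)(C)C(=O)C(C)C | intermediate
10 | lithium 1-methoxy-2,2,4-trimethyl-1-oxopent-3-en-3-olate (lithium enolate of 9, not isolated) | COC(=O)C(C)(C)C(O[Li])=C(C)C | intermediate
11 | methyl (7S)-2,2,4,4,8-pentamethyl-3,5-dioxo-7-[2,4,6-trihydroxy-3-methyl-5-(2-methylpropanoyl)phenyl]nonanoate (formed as its lithium phenoxide, not isolated) | CC(C)C(=O)c1c(O)c(C)c(O)c([C@@H](CC(=O)C(C)(C)C(=O)C(C)(C)C(=O)OC)C(C)C)c1O | intermediate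
12 | 5-hydroxy-2,2,6,6-tetramethyl-4-{(1S)-2-methyl-1-[2,4,6-trihydroxy-3-methyl-5-(2-methylpropanoyl)phenyl]propyl}cyclohex-4-ene-1,3-dione | Cc1c(O)c(C(=O)C(C)C)c(O)c([C@@H](C2=C(O)C(C)(C)C(=O)C(C)(C)C2=O)C(C)C)c1O | target

**Step count and risks**

Total steps: 5. Longest linear sequence: 4 steps (steps 1, 2, 3 and 5); step 4 is a one-step side branch.

Steps most likely to fail:

1. Step 5 (proposed new method). C-acylation of the hindered enolate may be outrun by proton transfer from the lactone CH2 or by O-acylation. Methoxide set free during ring closure may also open unreacted lactone by transesterification. Fallback with known chemistry, setting out from 6 and returning at 12: lactol 6 is opened and benzylated (BnBr, K2CO3, DMF) to (3S)-4-methyl-3-[2,4,6-tris(benzyloxy)-3-methyl-5-(2-methylpropanoyl)phenyl]pentanal F1. Aldol addition of enolate 10 (THF, −78 °C) gives the β-hydroxy ketone F2. Dess–Martin oxidation gives the tribenzylated 3,5-dioxo ester F3. Dieckmann cyclisation with KN(SiMe3)2 in THF gives the tribenzyl ether of the target F4. Hydrogenolysis (H2, Pd/C, EtOAc) then gives 12.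

2. Step 2. The acyl-deactivated arene may add too slowly to the hindered β-isopropyl iminium ion, so that uncatalysed addition or 1,2-addition erodes the enantioselectivity. Fallback, setting out from 3 and returning at 7 (steps 2 and 3 are passed by): Meldrum's acid and isobutyraldehyde are condensed (pyrrolidinium acetate, benzene) to 2,2-dimethyl-5-(2-methylpropylidene)-1,3-dioxane-4,6-dione F5. Heating 3 with F5 in pyridine at 80 °C should give the racemic lactone F6 by conjugate addition, lactonisation and decarboxylation. The 4S enantiomer, 7, is then separated by preparative chromatography on a chiral stationary phase.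

3. Step 3. Oxidative dearomatisation of the electron-rich triphenol ring may compete with dehydrogenation of the lactol. Fallback, setting out from 6 and returning at 7: the open-chain aldehyde tautomer is oxidised with chlorite (NaClO2, NaH2PO4, 2-methyl-2-butene, t-BuOH/H2O, 0 °C) to (3S)-4-methyl-3-[2,4,6-trihydroxy-3-methyl-5-(2-methylpropanoyl)phenyl]pentanoic acid F7. The acid is closed to 7 with catalytic TsOH in toluene at 50 °C.

**Further compounds**

F1 | step 5 | (3S)-4-methyl-3-[2,4,6-tris(benzyloxy)-3-methyl-5-(2-methylpropanoyl)phenyl]pentanal | CC(C)C(=O)c1c(OCc2ccccc2)c(C)c(OCc2ccccc2)c([C@@H](CC=O)C(C)C)c1OCc1ccccc1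
F2 | step 5 | methyl (7S)-5-hydroxy-2,2,4,4,8-pentamethyl-3-oxo-7-[2,4,6-tris(benzyloxy)-3-methyl-5-(2-methylpropanoyl)phenyl]nonanoate (both C5 epimers) | CC(C)C(=O)c1c(OCc2ccccc2)c(C)c(OCc2ccccc2)c([C@@H](CC(O)C(C)(C)C(=O)C(C)(C)C(=O)OC)C(C)C)c1OCc1ccccc1
F3 | step 5 | methyl (7S)-2,2,4,4,8-pentamethyl-3,5-dioxo-7-[2,4,6-tris(benzyloxy)-3-methyl-5-(2-methylpropanoyl)phenyl]nonanoate | CC(C)C(=O)c1c(OCc2ccccc2)c(C)c(OCc2ccccc2)c([C@@H](CC(=O)C(C)(C)C(=O)C(C)(C)C(=O)OC)C(C)C)c1OCc1ccccc1
F4 | step 5 | 5-hydroxy-2,2,6,6-tetramethyl-4-{(1S)-2-methyl-1-[2,4,6-tris(benzyloxy)-3-methyl-5-(2-methylpropanoyl)phenyl]propyl}cyclohex-4-ene-1,3-dione | CC(C)C(=O)c1c(OCc2ccccc2)c(C)c(OCc2ccccc2)c([C@@H](C2=C(O)C(C)(C)C(=O)C(C)(C)C2=O)C(C)C)c1OCc1ccccc1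
F5 | step 2 | 2,2-dimethyl-5-(2-methylpropylidene)-1,3-dioxane-4,6-dione | CC(C)C=C1C(=O)OC(C)(C)OC1=O
F6 | step 2 | racemic 5,7-dihydroxy-8-methyl-6-(2-methylpropanoyl)-4-(propan-2-yl)-3,4-dihydro-2H-chromen-2-one | CC(C)C(=O)c1c(O)c(C)c2OC(=O)CC(C(C)C)c2c1O
F7 | step 3 | (3S)-4-methyl-3-[2,4,6-trihydroxy-3-methyl-5-(2-methylpropanoyl)phenyl]pentanoic acid | CC(C)C(=O)c1c(O)c(C)c(O)c([C@@H](CC(O)=O)C(C)C)c1O
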